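**Plan**

- Retrosynthesis: the C2–Br and C3–Br bonds are cut first (pyrrole-ring bromination of 4,7-dibromoindole). C4–Br and C7–Br are then traced back to C–SiMe3 bonds, and the indole to an N-tosylindoline.
- The benzo ring is cut at C3a–C7a, C4–C5 and C6–C7. It carries only the para-related bromines at C4/C7 and hydrogens at C5/C6, so it unfolds into two silyl-capped alkynes linked through N1–C2–C3 plus one acetylene (C5–C6).
- The diyne is cut at N–C(sp) (copper-catalysed alkynylation) and at N–CH2 (Mitsunobu alkylation).
- Forward: the chain is assembled on nitrogen, then the five-membered nitrogen ring and the benzene ring arise together in one (2+2+2) cycloaddition. Silicon-to-bromine exchange, dehydrogenation, N-deprotection and C3/C2 bromination follow.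
- Stereochemistry: the target is planar and achiral, so no stereocentre has to be set.

Key step: step 4

Remark: the silylbutynol, tert-butyl tosylcarbamate, (bromoethynyl)trimethylsilane and acetylene are taken as purchasable.

**Route**

Step 1
Reactants: 1 4-(trimethylsilyl)but-3-yn-1-ol; 2 tert-butyl tosylcarbamate (N-Boc-p-toluenesulfonamide)
Product: 3 tert-butyl tosyl[4-(trimethylsilyl)but-3-yn-1-yl]carbamate
Conditions: PPh3, DIAD, THF, 0 °C → rt
Reagents that add atoms: none
Why: Mitsunobu N-alkylation, in which the acidic N–H of the Boc-activated sulfonamide protonates the PPh3/DIAD betaine and its anion displaces the oxyphosphonium of the unhindered primary alcohol by SN2, giving monoalkylation with the silylalkyne untouched.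

Step 2
Reactants: 3 tert-butyl tosyl[4-(trimethylsilyl)but-3-yn-1-yl]carbamate
Product: 4 4-methyl-N-[4-(trimethylsilyl)but-3-yn-1-yl]benzenesulfonamide
Conditions: CF3CO2H, CH2Cl2, 0 °C → rt
Reagents that add atoms: none
Why: Acid-mediated Boc cleavage (loss of the tert-butyl cation as 2-methylpropene, then decarboxylation) frees the secondary sulfonamide, while the N–S bond and the alkynyl C–Si bond are inert to CF3CO2H at room temperature.

Step 3
Reactants: 4 4-methyl-N-[4-(trimethylsilyl)but-3-yn-1-yl]benzenesulfonamide; 5 (bromoethynyl)trimethylsilane
Product: 6 4-methyl-N-[(trimethylsilyl)ethynyl]-N-[4-(trimethylsilyl)but-3-yn-1-yl]benzenesulfonamide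
Conditions: CuSO4·5H2O (10 mol%), 1,10-phenanthroline (20 mol%), K2CO3, toluene, 65 °C
Reagents that add atoms: none
Why: Copper-catalysed C(sp)–N cross-coupling of a sulfonamide with a 1-bromoalkyne (Ullmann-type ynamide synthesis) is well established for secondary tosylamides, and the weak anhydrous carbonate base leaves both alkynylsilanes in place.

Step 4
Reactants: 6 4-methyl-N-[(trimethylsilyl)ethynyl]-N-[4-(trimethylsilyl)but-3-yn-1-yl]benzenesulfonamide; 7 acetylene
Product: 8 1-tosyl-4,7-bis(trimethylsilyl)indoline
Conditions: RhCl(PPh3)3 (10 mol%), HC≡CH (1 atm), toluene, rt → 60 °C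
Reagents that add atoms: none
Why: RhCl(PPh3)3 sheds a phosphine and binds both alkynes of 6, and oxidative cyclisation on monovalent rhodium gives a bicyclic rhodacyclopentadiene of trivalent rhodium in which C3a–C7a is already formed. Acetylene then coordinates and inserts into a Rh–C bond, and reductive elimination forges the second of the C4–C5 and C6–C7 bonds and returns monovalent rhodium. The closest known reaction type is the rhodium-catalysed (2+2+2) cycloaddition of N-sulfonyl ynamide-tethered 1,6-diynes with monoalkynes, which gives N-sulfonylindolines. The five-membered nitrogen ring closes by intramolecular oxidative coupling of the two tethered alkynes across the N–CH2–CH2 linker, and the six-membered benzene ring closes by alkyne insertion followed by C–C reductive elimination from the seven-membered rhodacycle. No stereocentre is formed. The step needs cross-cyclotrimerisation to win over diyne self-coupling and acetylene oligomerisation, which the tether-assisted metallacycle formation, the two bulky SiMe3 termini and a standing excess of the small alkyne should secure, while the tether and the symmetry of acetylene leave no regiochemical choice, so silicon must end up at C4 and C7.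

Step 5
Reactants: 8 1-tosyl-4,7-bis(trimethylsilyl)indoline
Product: 10 4,7-dibromo-1-tosylindoline, via 7-bromo-1-tosyl-4-(trimethylsilyl)indoline 9 (not isolated)
Conditions: Br2 (2.05 equiv), CH2Cl2, −78 → 0 °C, dark
Reagents that add atoms: bromine, BrBr
Why: Electrophilic ipso-bromodesilylation of an aryltrimethylsilane (SEAr through a beta-silyl-stabilised arenium ion that loses Me3SiBr) is much faster than C–H bromination, so the nitrogen-activated C7 silane should go first, the C4 silane second, and two equivalents of Br2 should leave C5 and C6 untouched.

Step 6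
Reactants: 10 4,7-dibromo-1-tosylindoline
Product: 11 4,7-dibromo-1-tosyl-1H-indole
Conditions: DDQ (2 equiv), 1,4-dioxane, 100 °C
Reagents that add atoms: none
Why: DDQ dehydrogenation of an N-sulfonylindoline (hydride abstraction from the C2–C3 unit, then proton loss) is driven by formation of the aromatic pyrrole ring and tolerates aryl bromides and the sulfonamide.

Step 7
Reactants: 11 4,7-dibromo-1-tosyl-1H-indole
Product: 12 4,7-dibromo-1H-indole
Conditions: KOH, MeOH/THF/H2O, 50 °C
Reagents that add atoms: none
Why: Base-mediated N-desulfonylation of an N-tosylindole proceeds by attack of hydroxide or methoxide at sulfur because the indolide, here further stabilised by two bromine atoms, is a good leaving group, and aryl bromides do not react under these conditions.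

Step 8
Reactants: 12 4,7-dibromo-1H-indole
Product: 14 2,3,4,7-tetrabromo-1H-indole, via 3,4,7-tribromo-1H-indole 13 (not isolated)
Conditions: NBS (2.1 equiv), THF, −78 °C → rt, dark
Reagents that add atoms: N-bromosuccinimide, O=C1CCC(=O)N1Br
Why: Electrophilic aromatic bromination of the free indole with NBS takes C3 first and then C2 of the 3-bromoindole, since the pyrrole ring remains far more nucleophilic than the benzo ring, which two bromine atoms deactivate.

**Compound list**

1 | 4-(trimethylsilyl)but-3-yn-1-ol | C[Si](C)(C)C#CCCO | starting material
2 | tert-butyl tosylcarbamate (N-Boc-p-toluenesulfonamide) | CC(C)(C)OC(=O)NS(=O)(=O)c1ccc(C)cc1 | starting material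
3 | tert-butyl tosyl[4-(trimethylsilyl)but-3-yn-1-yl]carbamate | C[Si](C)(C)C#CCCN(C(=O)OC(C)(C)C)S(=O)(=O)c1ccc(C)cc1 | intermediate
4 | 4-methyl-N-[4-(trimethylsilyl)but-3-yn-1-yl]benzenesulfonamide | C[Si](C)(C)C#CCCNS(=O)(=O)c1ccc(C)cc1 | intermediate
5 | (bromoethynyl)trimethylsilane | C[Si](C)(C)C#CBr | starting material
6 | 4-methyl-N-[(trimethylsilyl)ethynyl]-N-[4-(trimethylsilyl)but-3-yn-1-yl]benzenesulfonamide | C[Si](C)(C)C#CCCN(C#C[Si](C)(C)C)S(=O)(=O)c1ccc(C)cc1 | intermediate
7 | acetylene | C#C | starting material
8 | 1-tosyl-4,7-bis(trimethylsilyl)indoline | C[Si](C)(C)c1ccc([Si](C)(C)C)c2c1CCN2S(=O)(=O)c1ccc(C)cc1 | intermediate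
9 | 7-bromo-1-tosyl-4-(trimethylsilyl)indoline | C[Si](C)(C)c1ccc(Br)c2c1CCN2S(=O)(=O)c1ccc(C)cc1 | intermediate
10 | 4,7-dibromo-1-tosylindoline | Brc1ccc(Br)c2c1CCN2S(=O)(=O)c1ccc(C)cc1 | intermediate
11 | 4,7-dibromo-1-tosyl-1H-indole | Brc1ccc(Br)c2c1ccn2S(=O)(=O)c1ccc(C)cc1 | intermediate
12 | 4,7-dibromo-1H-indole | Brc1ccc(Br)c2[nH]ccc12 | intermediate
13 | 3,4,7-tribromo-1H-indole | Brc1c[nH]c2c(Br)ccc(Br)c12 | intermediate
14 | 2,3,4,7-tetrabromo-1H-indole | Brc1[nH]c2c(Br)ccc(Br)c2c1Br | target

**Step count**

Total steps: 8. Longest linear sequence: 8 steps (from 1 to 14).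

**Steps most likely to fail**

Step 4. Oxidative cyclisation at two silyl-capped alkyne termini may be slow, so that acetylene oligomerisation and catalyst deactivation overtake the cross-cycloaddition. The fallback sets out from 6 and replaces the gas by a liquid acetylene equivalent under a more electrophilic catalyst. With [Rh(cod)2]BF4 and BINAP (a cationic complex of monovalent rhodium) and an excess of vinyl acetate in 1,2-dichloroethane, alkene insertion into the rhodacycle should give the cyclohexadiene 1-tosyl-4,7-bis(trimethylsilyl)-2,3,5,6-tetrahydro-1H-indol-5-yl acetate F1. This should lose acetic acid in the same flask and aromatise, so the fallback comes back to the route at 8.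

Step 5. C–H bromination para to the indoline nitrogen (C5) may compete with ipso attack at the less activated C4 silane, followed by acid-induced loss of silicon, which would misplace or lose a bromine. The fallback sets out from 8 and changes the oxidation level before halogenation. DDQ in hot toluene should give 1-tosyl-4,7-bis(trimethylsilyl)-1H-indole F2, in which the nitrogen lone pair belongs to the pyrrole sextet and no longer activates C5. Br2 (3 equiv) in CH2Cl2 at low temperature should then brominate C3 and replace both silyl groups, giving 3,4,7-tribromo-1-tosyl-1H-indole F3. KOH in MeOH/THF removes the tosyl group and the fallback comes back to the route at 13, which needs only one equivalent of NBS to reach 14.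

Step 6. Hydride abstraction by DDQ from an indoline that carries both an N-sulfonyl group and two bromines may be sluggish, leaving incomplete conversion or decomposition under forcing conditions. The fallback sets out from 10 and removes the sulfonyl group before the oxidation. CF3SO3H in 1,2-dichloroethane at about 90 °C, followed by aqueous work-up, should cleave the N–S bond of the electron-poor N-arylsulfonamide to give 4,7-dibromoindoline F4. MnO2 in CH2Cl2 at room temperature should then dehydrogenate the free indoline, and the fallback comes back to the route at 12, so step 7 is no longer needed.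

**Further compounds**

F1 | step 4 | 1-tosyl-4,7-bis(trimethylsilyl)-2,3,5,6-tetrahydro-1H-indol-5-yl acetate | CC(=O)OC1CC(=C2N(CCC2=C1[Si](C)(C)C)S(=O)(=O)c1ccc(C)cc1)[Si](C)(C)C
F2 | step 5 | 1-tosyl-4,7-bis(trimethylsilyl)-1H-indole | C[Si](C)(C)c1ccc([Si](C)(C)C)c2c1ccn2S(=O)(=O)c1ccc(C)cc1
F3 | step 5 | 3,4,7-tribromo-1-tosyl-1H-indole | Brc1cn(S(=O)(=O)c2ccc(C)cc2)c2c(Br)ccc(Br)c12
F4 | step 6 | 4,7-dibromoindoline | Brc1ccc(Br)c2c1CCN2
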